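**Assumption:** Kuwanon C has no stereocentres (achiral), so no enantiocontrol is needed. The only stereocentre in the route is the epimerisable C-2 of diketone **20**, which is destroyed in Step 16.

## Retrosynthetic overview
1. Kuwanon C comes from global deprotection of a protected 3,8-diprenylflavone. The pyranone ring is the last ring formed, by cyclodehydration of a 1,3-diketone.
2. The diketone comes from a Baker–Venkataraman acyl transfer of an aryl ester. The ester joins an A-ring ketone (8-prenyl, 5-OBn, 7-OMOM, carrying the 3-prenyl as a 5-methylhex-4-enoyl chain) to a 2,4-bis(MOMO)benzoyl chloride (B ring).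
3. The A-ring ketone is built from resorcinol by directed ortho-metalation (DoM) prenylation, Ir C–H borylation and oxidation (third oxygen), DoM acylation with a Weinreb amide, and chelation-controlled ortho-MOM cleavage.
4. The B-ring acid comes from resorcinol by Kolbe–Schmitt carboxylation. The Weinreb amide comes from homoprenyl bromide and CO2.

## Route

**Step 1**
Reactants: **1** resorcinol
Product: **2** 1,3-bis(methoxymethoxy)benzene
Conditions: NaH, MOMCl, THF/DMF, 0 °C → rt
Reagents that add atoms: MOMCl, COCCl
Why: Double Williamson-type O-alkylation gives the MOM-protected resorcinol, an excellent DoM substrate.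

**Step 2**
Reactants: **2**; **3** prenyl bromide (1-bromo-3-methylbut-2-ene)
Product: **4** 2-prenyl-1,3-bis(MOMO)benzene
Conditions: n-BuLi, THF, 0 °C; then CuI (10 mol%), **3**, –20 °C → rt
Reagents that add atoms: prenyl bromide (**3**), CC(C)=CCBr
Why: Directed ortho-metalation occurs at C-2, between the two MOM ethers. Cu(I)-catalysed SN2 allylation then gives the linear prenyl group at what becomes C-8.

**Step 3**
Reactants: **4**
Product: **5** 2-[3,5-bis(MOMO)-4-prenylphenyl]-4,4,5,5-tetramethyl-1,3,2-dioxaborolane
Conditions: B2pin2, [Ir(OMe)(cod)]2 (1.5 mol%), dtbpy (3 mol%), THF, 80 °C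
Reagents that add atoms: B2pin2, CC1(C)OB(OC1(C)C)B1OC(C)(C)C(C)(C)O1
Why: Ir-catalysed C–H borylation is sterically controlled and goes to the only C–H that is meta to both OMOM groups and flanked by no substituent (C-5). This sets the future 5-oxygen.

**Step 4**
Reactants: **5**
Product: **6** 3,5-bis(MOMO)-4-prenylphenol
Conditions: 30% H2O2, NaOH, THF/H2O, 0 °C → rt; then aq. NH4Cl
Reagents that add atoms: hydrogen peroxide, OO
Why: Oxidative deborylation (Bpin → OH) with retention of position. The MOM groups and the prenyl alkene are stable to basic peroxide.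

**Step 5**
Reactants: **6**
Product: **7** 5-(benzyloxy)-1,3-bis(MOMO)-2-prenylbenzene
Conditions: BnBr, K2CO3, DMF, rt
Reagents that add atoms: benzyl bromide, BrCc1ccccc1
Why: Williamson etherification. The benzyl group distinguishes the future 5-oxygen from the MOM groups so that a later chelation-controlled MOM cleavage is selective.

**Step 6**
Reactants: **8** homoprenyl bromide (5-bromo-2-methylpent-2-ene); **9** CO2
Product: **10** 5-methylhex-4-enoic acid
Conditions: Mg, THF, reflux; then CO2, –78 °C → rt; then 1 M HCl (brief)
Reagents that add atoms: carbon dioxide (**9**), O=C=O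
Why: Grignard carboxylation. The homoallylic Grignard is configurationally and constitutionally stable and gives the C7 acid that supplies C-3 plus its prenyl group.

**Step 7**
Reactants: **10**; **11** N,O-dimethylhydroxylamine hydrochloride
Product: **12** N-methoxy-N,5-dimethylhex-4-enamide (Weinreb amide)
Conditions: EDC·HCl, HOBt, i-Pr2NEt, CH2Cl2, rt
Reagents that add atoms: MeNH(OMe)·HCl (**11**), CNOC.Cl
Why: Carbodiimide amide coupling gives an acyl donor that will stop at the ketone stage.

**Step 8**
Reactants: **7**; **12**
Product: **13** 1-[6-(benzyloxy)-2,4-bis(MOMO)-3-prenylphenyl]-5-methylhex-4-en-1-one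
Conditions: n-BuLi, TMEDA, THF, –78 → –30 °C; then **12**, –78 °C → rt; aq. NH4Cl
Reagents that add atoms: Weinreb amide (**12**), CON(C)C(=O)CCC=C(C)C
Why: DoM. The two equivalent C–H positions lie between OMOM and OBn, so acylation has one regiochemical outcome. The Weinreb tetrahedral intermediate prevents over-addition, so the ketone is formed cleanly.

**Step 9**
Reactants: **13**
Product: **14** 1-[6-(benzyloxy)-2-hydroxy-4-(MOMO)-3-prenylphenyl]-5-methylhex-4-en-1-one
Conditions: MgBr2·OEt2, n-PrSH, Et2O, rt
Reagents that add atoms: none
Why: Mg2+ chelates the ketone and the ortho MOM oxygen, so only the MOM flanked by the acyl and prenyl groups (future C8a–O) is cleaved. The para MOM and the benzyl ether are untouched. The product phenol is H-bonded to the carbonyl.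

**Step 10**
Reactants: **1** resorcinol; **9** CO2
Product: **15** 2,4-dihydroxybenzoic acid
Conditions: KHCO3, CO2, H2O, 90 °C; then HCl to pH 1
Reagents that add atoms: carbon dioxide, O=C=O
Why: Kolbe–Schmitt-type carboxylation of resorcinol, which occurs ortho to one OH and para to the other.

**Step 11**
Reactants: **15**
Product: **16** MOM 2,4-bis(MOMO)benzoate
Conditions: MOMCl (3.5 equiv), i-Pr2NEt, CH2Cl2, 0 °C → rt
Reagents that add atoms: MOMCl, COCCl
Why: Both phenols and the carboxylic acid are alkylated, giving a single fully protected intermediate.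

**Step 12**
Reactants: **16**
Product: **17** 2,4-bis(methoxymethoxy)benzoic acid
Conditions: LiOH, THF/MeOH/H2O, rt; acidify to pH 4 with citric acid
Reagents that add atoms: lithium hydroxide/water, [Li+].[OH-] and O
Why: The MOM ester (an activated ester) is saponified much faster than the acetal ethers, which survive the basic conditions.

**Step 13**
Reactants: **17**
Product: **18** 2,4-bis(methoxymethoxy)benzoyl chloride
Conditions: Ghosez reagent, CH2Cl2, 0 °C → rt, 1 h (used crude)
Reagents that add atoms: 1-chloro-N,N,2-trimethylpropenylamine, CC(C)=C(Cl)N(C)C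
Why: Acid chloride formation under neutral conditions (no free HCl), so the MOM ethers survive.

**Step 14 (fragment coupling)**
Reactants: **14**; **18**
Product: **19** aryl ester of **14** with the B-ring acid
Conditions: DMAP (1 equiv), pyridine, CH2Cl2, 0 °C → 40 °C
Reagents that add atoms: none
Why: DMAP-catalysed O-acylation joins the A-ring and B-ring fragments. The hindered, H-bonded phenol is acylated by the reactive acid chloride.

**Step 15**
Reactants: **19**
Product: **20** 1-[2-hydroxy-6-BnO-4-MOMO-3-prenylphenyl]-3-[2,4-bis(MOMO)phenyl]-2-prenylpropane-1,3-dione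
Conditions: LiHMDS (3 equiv), THF, –78 °C → rt; aq. NH4Cl
Reagents that add atoms: none
Why: Baker–Venkataraman rearrangement. The ketone enolate attacks the ester through a six-membered transition state and forms the C–C bond that carries the 3-prenyl group. The new C-2 stereocentre is racemic and epimerisable and is removed in Step 16.

**Step 16**
Reactants: **20**
Product: **21** 5-OBn-3,8-diprenyl-7-MOMO-2-[2,4-bis(MOMO)phenyl]chromen-4-one
Conditions: PPh3, DIAD, THF, 0 °C → rt
Reagents that add atoms: none
Why: Mitsunobu cyclodehydration. The enol OH is activated and the A-ring phenol closes the pyranone by addition–elimination. Only the A-ring phenol is free, so there is no isomeric closure through the B ring, and the acid-labile MOM groups are untouched.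

**Step 17**
Reactants: **21**
Product: **22** Kuwanon C
Conditions: BCl3 (10 equiv), pentamethylbenzene, CH2Cl2, –78 → 0 °C; quench with MeOH at –78 °C
Reagents that add atoms: none
Why: BCl3 cleaves the four MOM ethers and, with the cation scavenger, the aryl benzyl ether (5-OBn, assisted by chelation to C-4=O). The 3- and 8-prenyl alkenes survive at low temperature.

## Compound list
1 | resorcinol | Oc1cccc(O)c1 | starting material
2 | 1,3-bis(methoxymethoxy)benzene | COCOc1cccc(OCOC)c1 | intermediate
3 | prenyl bromide | CC(C)=CCBr | starting material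
4 | 2-prenyl-1,3-bis(MOMO)benzene | COCOc1cccc(OCOC)c1CC=C(C)C | intermediate
5 | aryl pinacolboronate | COCOc1cc(B2OC(C)(C)C(C)(C)O2)cc(OCOC)c1CC=C(C)C | intermediate
6 | 3,5-bis(MOMO)-4-prenylphenol | COCOc1cc(O)cc(OCOC)c1CC=C(C)C | intermediate
7 | 5-benzyloxy-1,3-bis(MOMO)-2-prenylbenzene | COCOc1cc(OCc2ccccc2)cc(OCOC)c1CC=C(C)C | intermediate
8 | 5-bromo-2-methylpent-2-ene | CC(C)=CCCBr | starting material
9 | carbon dioxide | O=C=O | starting material
10 | 5-methylhex-4-enoic acid | CC(C)=CCCC(=O)O | intermediate
11 | N,O-dimethylhydroxylamine hydrochloride | CNOC.Cl | starting material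
12 | N-methoxy-N,5-dimethylhex-4-enamide | CON(C)C(=O)CCC=C(C)C | intermediate
13 | tris-protected A-ring ketone | COCOc1cc(OCc2ccccc2)c(C(=O)CCC=C(C)C)c(OCOC)c1CC=C(C)C | intermediate
14 | A-ring 2-hydroxyaryl ketone | COCOc1cc(OCc2ccccc2)c(C(=O)CCC=C(C)C)c(O)c1CC=C(C)C | intermediate
15 | 2,4-dihydroxybenzoic acid | OC(=O)c1ccc(O)cc1O | intermediate
16 | MOM 2,4-bis(MOMO)benzoate | COCOC(=O)c1ccc(OCOC)cc1OCOC | intermediate
17 | 2,4-bis(MOMO)benzoic acid | COCOc1ccc(C(=O)O)c(OCOC)c1 | intermediate
18 | 2,4-bis(MOMO)benzoyl chloride | COCOc1ccc(C(=O)Cl)c(OCOC)c1 | intermediate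
19 | aryl ester (coupled) | COCOc1cc(OCc2ccccc2)c(C(=O)CCC=C(C)C)c(OC(=O)c2ccc(OCOC)cc2OCOC)c1CC=C(C)C | intermediate
20 | 2-prenyl-1,3-diketone (racemic, epimerisable centre) | COCOc1cc(OCc2ccccc2)c(C(=O)C(CC=C(C)C)C(=O)c2ccc(OCOC)cc2OCOC)c(O)c1CC=C(C)C | intermediate
21 | protected 3,8-diprenylflavone | O=c1c(CC=C(C)C)c(-c2ccc(OCOC)cc2OCOC)oc2c(CC=C(C)C)c(OCOC)cc(OCc3ccccc3)c12 | intermediate
22 | Kuwanon C | CC(C)=CCc1c(-c2ccc(O)cc2O)oc2c(CC=C(C)C)c(O)cc(O)c2c1=O | target

## Totals
- Total steps: 17.
- Longest linear sequence: 11 (Steps 1, 2, 3, 4, 5, 8, 9, 14, 15, 16, 17).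

## Three steps most likely to fail
1. **Step 9 (selective ortho-MOM cleavage).** Fallback: desymmetrise resorcinol from the start, using mono-TBS resorcinol → MOM → DoM prenylation → borylation/oxidation/MOM → TBAF. Then use the free phenol to direct Casnati–Skattebøl ortho-formylation, add homoprenylMgBr (from **8**), and oxidise (DMP) to reach the same kind of free-ortho-OH ketone.
2. **Step 15 (Baker–Venkataraman on the hindered, α-branched ketone).** Fallback: use N-methoxy-N-methylacetamide in Step 8 to give the methyl ketone. Run an unbranched Baker–Venkataraman reaction, then C-prenylate the diketone with prenyl bromide/K2CO3 before cyclisation.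
3. **Step 16 (Mitsunobu cyclodehydration of the 2-substituted diketone).** Fallback: convert the diketone to its enol triflate (Tf2O, 2,6-lutidine) and close the ring by K2CO3-mediated intramolecular vinylic substitution by the phenoxide.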